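**Strategy.** In the bottom flavan unit, the ring oxygen O1 on C8a and the interflavan carbon on C8 are ortho neighbours on ring A, with the C7 oxygen flanking C8. Both bonds are therefore made at once from a C8–C8a aryne: a tethered C2 alkoxide closes ring C at C8a and the C8 anion is formylated, the formyl carbon becoming C4 of the middle unit. The precursor is an open-chain syn alcohol bearing an ortho-silylaryl triflate. The aldehyde is then grown into the 2,3-cis-3,4-cis middle unit through a chiral aryl propargyl ether and a 2H-chromene, and the top unit is added as a 4-ketone to the 8-lithio dimer, followed by ionic reduction, C4 hydroxylation and hydrogenolysis.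

Key step: step 11

Assumption: the BINOL–Ti(OiPr)4 alkynylation is taken to follow its usual sense for aryl aldehydes ((S)-BINOL gives the R carbinol), so (R)-BINOL is specified for the S carbinol 30.

**Route**

Step 1
Reactants: 1 3,5-bis(benzyloxy)phenol
Product: 2 2-bromo-3,5-bis(benzyloxy)phenol
Conditions: NBS (1.0 equiv), i-Pr2NH (10 mol %), CH2Cl2, −20 → 0 °C
Reagents that add atoms: N-bromosuccinimide, O=C1CCC(=O)N1Br
Why: Amine-catalysed electrophilic bromination delivers bromine from a hydrogen-bonded N-bromoamine to the position ortho to the hydroxyl, while the para position is shielded by two flanking benzyloxy groups.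

Step 2
Reactants: 2 2-bromo-3,5-bis(benzyloxy)phenol
Product: 3 3-bromo-4,6-bis(benzyloxy)-2-hydroxybenzaldehyde
Conditions: MgCl2, Et3N, (CH2O)n, MeCN, reflux
Reagents that add atoms: paraformaldehyde (as formaldehyde), C=O
Why: Magnesium-phenoxide-directed ortho-formylation (Casnati–Skattebøl reaction) can only go to the one remaining free ortho position.

Step 3
Reactants: 3 3-bromo-4,6-bis(benzyloxy)-2-hydroxybenzaldehyde
Product: 4 2-bromo-3,5-bis(benzyloxy)-6-(hydroxymethyl)phenol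
Conditions: NaBH4, THF/MeOH, 0 °C
Reagents that add atoms: none
Why: Borohydride reduction of the aldehyde leaves the aryl bromide and the benzyl ethers untouched.

Step 4
Reactants: 4 2-bromo-3,5-bis(benzyloxy)-6-(hydroxymethyl)phenol
Product: 8 3,5-bis(benzyloxy)-2-(hydroxymethyl)-6-(trimethylsilyl)phenyl trifluoromethanesulfonate, via bis-silyl ether 5 (not isolated), via lithium phenoxide 6 (not isolated), via silyl ether triflate 7 (not isolated)
Conditions: TMSCl, Et3N, THF, 0 °C; n-BuLi, THF, −78 °C; PhNTf2, −78 → 0 °C; citric acid, MeOH, 0 °C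
Reagents that add atoms: chlorotrimethylsilane, C[Si](C)(C)Cl; N-phenylbis(trifluoromethanesulfonimide), O=S(=O)(N(c1ccccc1)S(=O)(=O)C(F)(F)F)C(F)(F)F
Why: Bromine–lithium exchange on the bis-silyl ether triggers the retro-Brook 1,3-shift of silicon from oxygen to the ortho carbon, the freed phenoxide is triflated, and mild acidic methanolysis cleaves only the alkyl silyl ether.

Step 5
Reactants: 8 3,5-bis(benzyloxy)-2-(hydroxymethyl)-6-(trimethylsilyl)phenyl triflate
Product: 9 3,5-bis(benzyloxy)-2-(bromomethyl)-6-(trimethylsilyl)phenyl trifluoromethanesulfonate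
Conditions: CBr4, PPh3, CH2Cl2, 0 °C; used at once
Reagents that add atoms: carbon tetrabromide, BrC(Br)(Br)Br
Why: The Appel reaction converts the benzylic alcohol to the bromide under neutral conditions without an electrophilic bromine source that could ipso-desilylate the electron-rich aryl silane.

Step 6
Reactants: 10 (R)-4-benzyl-2-oxazolidinone; 11 benzyloxyacetyl chloride
Product: 13 (R)-4-benzyl-3-(benzyloxyacetyl)oxazolidin-2-one, via lithium amide 12 (not isolated)
Conditions: n-BuLi, THF, −78 °C; then 11, −78 → 0 °C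
Reagents that add atoms: none
Why: N-acylation of the lithiated oxazolidinone by the acid chloride gives the glycolate imide.

Step 7
Reactants: 13 (R)-4-benzyl-3-(benzyloxyacetyl)oxazolidin-2-one; 9 benzylic bromide
Product: 15 (R)-4-benzyl-3-[(2S)-2-(benzyloxy)-3-[4,6-bis(benzyloxy)-2-(trifluoromethylsulfonyloxy)-3-(trimethylsilyl)phenyl]propanoyl]oxazolidin-2-one, via sodium enolate 14 (not isolated)
Conditions: NaN(SiMe3)2, THF, −78 °C; then 9, −78 → −45 °C
Reagents that add atoms: none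
Why: In this Evans alkylation the chelated Z-glycolate enolate is attacked by the activated benzylic bromide on the face opposite the auxiliary benzyl group, which sets the S centre that becomes C3 of the flavan.

Step 8
Reactants: 15 alkylated imide
Product: 16 (2S)-2-(benzyloxy)-3-[4,6-bis(benzyloxy)-2-(trifluoromethylsulfonyloxy)-3-(trimethylsilyl)phenyl]propan-1-ol
Conditions: LiBH4, MeOH (1 equiv), Et2O, 0 °C
Reagents that add atoms: none
Why: Reductive cleavage of the N-acyl oxazolidinone releases the primary alcohol and the auxiliary while the aryl triflate, the aryl silane and the stereocentre stay intact.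

Step 9
Reactants: 16 primary alcohol
Product: 17 (2S)-2-(benzyloxy)-3-[4,6-bis(benzyloxy)-2-(trifluoromethylsulfonyloxy)-3-(trimethylsilyl)phenyl]propanal
Conditions: Dess–Martin periodinane, NaHCO3, CH2Cl2, 0 °C; used crude
Reagents that add atoms: none
Why: Dess–Martin oxidation under buffered, non-basic conditions gives the α-benzyloxy aldehyde without epimerisation.

Step 10
Reactants: 17 α-benzyloxy aldehyde; 18 1-(benzyloxy)-4-bromobenzene
Product: 20 (1S,2S)-2-(benzyloxy)-1-[4-(benzyloxy)phenyl]-3-[4,6-bis(benzyloxy)-2-(trifluoromethylsulfonyloxy)-3-(trimethylsilyl)phenyl]propan-1-ol, via Grignard reagent 19 (not isolated)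
Conditions: 18, Mg, THF; then 17, MgBr2·OEt2, CH2Cl2, −78 °C
Reagents that add atoms: none
Why: Cram-chelate Grignard addition, in which magnesium bridges the carbonyl and the α-benzyloxy oxygen and the aryl group enters from the side of the α-hydrogen, gives the syn (1S,2S) alcohol.

Step 11
Reactants: 20 syn alcohol bearing the ortho-silylaryl triflate; 21 N,N-dimethylformamide
Product: 26 (2S,3S)-3,5,7-tris(benzyloxy)-2-[4-(benzyloxy)phenyl]chromane-8-carbaldehyde, via potassium alkoxide 22 (not isolated), via aryne alkoxide 23 (not isolated), via C8 aryl anion 24 (not isolated), via hemiaminal alkoxide 25 (not isolated)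
Conditions: KH, THF, −20 °C; then DMF (10 equiv), KF, 18-crown-6, THF, −20 °C → rt; aq. NH4Cl
Reagents that add atoms: none
Why: Proposed new method: KH converts the only acidic proton into alkoxide 22, fluoride then removes the silyl group with loss of triflate to give the C8–C8a aryne 23, the alkoxide adds to C8a, and the C8 aryl anion 24, left without a proton source, adds to DMF to give hemiaminal 25, which collapses to the aldehyde on work-up. The closest known reactions are intramolecular additions of tethered alcohols to arynes that give chromans and intermolecular aryne three-component couplings in which the aryl anion is trapped by a carbonyl electrophile; their merger through an alkoxide tether and DMF has not been shown. Ring C closes in a 6-exo-dig mode through the O1–C8a bond, the triple bond lying outside the new ring. No stereocentre is created, and because the C2–O bond is never broken the syn arrangement of 20 becomes 2,3-cis directly. The step needs attack at C8a and not at C8, which the three-atom tether enforces (attack at C8 would need a meta-bridged ring) and the inductive pull of the C7 benzyloxy group reinforces by placing the negative charge at C8. It also needs capture of the anion by DMF ahead of protonation or triflyl transfer, which is served by pre-forming the alkoxide with KH so that no O–H or N–H acid remains, by excess DMF, and by the shielded position of the triflate between the silyl group and the benzylic carbon.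

Step 12
Reactants: 26 bottom-unit 8-carbaldehyde
Product: 27 (2S,3S)-3,5,7-tris(benzyloxy)-2-[4-(benzyloxy)phenyl]-8-ethynylchromane
Conditions: dimethyl (1-diazo-2-oxopropyl)phosphonate, K2CO3, MeOH/THF, rt
Reagents that add atoms: dimethyl (1-diazo-2-oxopropyl)phosphonate, COP(=O)(OC)C(=[N+]=[N-])C(C)=O
Why: Seyferth–Gilbert homologation with the Ohira–Bestmann reagent turns the aldehyde into the terminal alkyne, the formyl carbon becoming the alkyne carbon on C8 (future C4 of the middle unit).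

Step 13
Reactants: 27 8-ethynyl bottom unit; 28 4-(benzyloxy)benzaldehyde
Product: 30 (1S)-1-[4-(benzyloxy)phenyl]-3-[(2S,3S)-3,5,7-tris(benzyloxy)-2-(4-benzyloxyphenyl)chroman-8-yl]prop-2-yn-1-ol, via alkynylzinc 29 (not isolated)
Conditions: Et2Zn, toluene, reflux; then (R)-BINOL (20 mol %), Ti(OiPr)4 (50 mol %), 28, CH2Cl2, rt
Reagents that add atoms: none
Why: In this BINOL–titanium-catalysed alkynylzinc addition the chiral Lewis acid directs the alkynyl group to the Re face of the aldehyde, giving the S carbinol.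

Step 14
Reactants: 30 S propargylic alcohol; 2 2-bromo-3,5-bis(benzyloxy)phenol
Product: 31 2-bromo-3,5-bis(benzyloxy)phenyl (1R)-1-[4-(benzyloxy)phenyl]-3-[(2S,3S)-3,5,7-tris(benzyloxy)-2-(4-benzyloxyphenyl)chroman-8-yl]prop-2-ynyl ether
Conditions: PPh3, DIAD, toluene, −20 °C
Reagents that add atoms: none
Why: In the Mitsunobu reaction the acidic bromophenol displaces the alkoxyphosphonium group by SN2 with inversion, which sets the R centre that becomes C2 of the middle unit, and the cold non-polar medium is chosen to disfavour ionisation.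

Step 15
Reactants: 31 aryl propargyl ether
Product: 32 (2S)-8-bromo-5,7-bis(benzyloxy)-2-[4-(benzyloxy)phenyl]-4-[(2S,3S)-3,5,7-tris(benzyloxy)-2-(4-benzyloxyphenyl)chroman-8-yl]-2H-chromene
Conditions: Ph3PAuNTf2 (5 mol %), CH2Cl2, rt
Reagents that add atoms: none
Why: Gold-catalysed 6-endo-dig hydroarylation lets the only free ortho carbon of the phloroglucinol-type ring attack the activated alkyne at the carbon bearing the bottom-unit aryl group, closing ring C of the middle unit without touching C2.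

Step 16
Reactants: 32 2H-chromene
Product: 34 (2R,3S)-8-bromo-5,7-bis(benzyloxy)-2-[4-(benzyloxy)phenyl]-4-[(2S,3S)-3,5,7-tris(benzyloxy)-2-(4-benzyloxyphenyl)chroman-8-yl]chroman-3-ol (2,3-trans-3,4-trans; C4 aryl cis to C2 aryl), via alkylborane 33 (not isolated)
Conditions: BH3·THF, THF, 0 °C → rt; then NaOH, H2O2
Reagents that add atoms: hydrogen peroxide, OO
Why: Hydroboration–oxidation adds hydrogen to C4 and boron to C3 syn and on the face opposite the C2 aryl group, so the C4 aryl ends cis to the C2 aryl and the C3 hydroxyl trans to both.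

Step 17
Reactants: 34 all-trans alcohol
Product: 35 (2R)-8-bromo-5,7-bis(benzyloxy)-2-[4-(benzyloxy)phenyl]-4-[(2S,3S)-3,5,7-tris(benzyloxy)-2-(4-benzyloxyphenyl)chroman-8-yl]chroman-3-one (2,4-cis)
Conditions: Dess–Martin periodinane, NaHCO3, CH2Cl2, 0 °C; used crude
Reagents that add atoms: none
Why: Buffered Dess–Martin oxidation gives the ketone without enolisation of the two flanking aryl-bearing centres.

Step 18
Reactants: 35 2,4-cis ketone
Product: 36 (2R,3R)-8-bromo-5,7-bis(benzyloxy)-2-[4-(benzyloxy)phenyl]-4-[(2S,3S)-3,5,7-tris(benzyloxy)-2-(4-benzyloxyphenyl)chroman-8-yl]chroman-3-ol (2,3-cis-3,4-cis)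
Conditions: LiBH(s-Bu)3, THF, −78 °C
Reagents that add atoms: none
Why: The bulky hydride attacks the ketone from the face opposite both aryl groups, so the hydroxyl ends cis to both, the same tactic that turns 2,3-trans into 2,3-cis flavan-3-ols.

Step 19
Reactants: 36 all-cis alcohol
Product: 37 (2R,3R)-8-bromo-3,5,7-tris(benzyloxy)-2-[4-(benzyloxy)phenyl]-4-[(2S,3S)-3,5,7-tris(benzyloxy)-2-(4-benzyloxyphenyl)chroman-8-yl]chromane (all-cis)
Conditions: NaH, BnBr, Bu4NI (cat.), DMF, 0 °C → rt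
Reagents that add atoms: benzyl bromide, BrCc1ccccc1
Why: Williamson benzylation removes the last acidic proton before the halogen–lithium exchange.

Step 20
Reactants: 20 syn alcohol bearing the ortho-silylaryl triflate
Product: 39 (2S,3S)-3,5,7-tris(benzyloxy)-2-[4-(benzyloxy)phenyl]chromane, via aryne 38 (not isolated)
Conditions: CsF, MeCN, rt
Reagents that add atoms: none
Why: Fluoride-induced aryne formation is followed by intramolecular addition of the hydroxyl to C8a and proton transfer to C8, the known protonating counterpart of step 11, again with retention at C2 and hence 2,3-cis.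

Step 21
Reactants: 39 tetra-O-benzyl-ent-epiafzelechin
Product: 40 (2S,3S,4R)-3,5,7-tris(benzyloxy)-2-[4-(benzyloxy)phenyl]chroman-4-ol (3,4-trans)
Conditions: DDQ, CH2Cl2/H2O, rt
Reagents that add atoms: water, O
Why: DDQ abstracts hydride from the benzylic C4 and water adds to the cation anti to the pseudo-axial 3-benzyloxy group, giving the 3,4-trans alcohol.

Step 22
Reactants: 40 4-hydroxy flavan
Product: 41 (2S,3R)-3,5,7-tris(benzyloxy)-2-[4-(benzyloxy)phenyl]chroman-4-one (2,3-cis)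
Conditions: Dess–Martin periodinane, NaHCO3, CH2Cl2, rt
Reagents that add atoms: none
Why: Buffered Dess–Martin oxidation gives the ketone without epimerising the adjacent C3 centre.

Step 23
Reactants: 37 dimer 8-bromide; 41 top-unit 4-ketone
Product: 43 trimeric tertiary alcohol (top-unit C4 bears OH and the middle-unit C8; configuration at this carbon not defined), via aryllithium 42 (not isolated)
Conditions: 37, t-BuLi, THF, −78 °C; then 41, −78 → 0 °C
Reagents that add atoms: none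
Why: Bromine–lithium exchange followed by 1,2-addition of the 8-lithioflavan to the flavan-4-one is known for benzylated flavans, and the configuration of the new carbinol is irrelevant because it is ionised in the next step.

Step 24
Reactants: 43 trimeric tertiary alcohol
Product: 44 dodeca-O-benzyl trimer (top unit 2S,3S and 2,3-cis-3,4-cis; middle unit 2R,3R and 2,3-cis-3,4-cis; bottom unit 2S,3S with C4 as CH2)
Conditions: Bu3SnH, CF3CO2H, CH2Cl2, 0 °C
Reagents that add atoms: none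
Why: In this ionic hydrogenation acid ionises the tertiary dibenzylic alcohol and the tin hydride delivers hydride to the face of the C4 cation opposite the 3-benzyloxy group, which places the middle-unit aryl cis to it.

Step 25
Reactants: 44 dodeca-O-benzyl trimer
Product: 45 dodeca-O-benzyl trimer 4-ol (bottom unit 2S,3S,4R; 3,4-trans)
Conditions: DDQ, CH2Cl2/H2O, rt
Reagents that add atoms: water, O
Why: DDQ abstracts hydride from the only benzylic methylene, C4 of the bottom unit, the two interflavan methines being shielded, and water adds anti to the 3-benzyloxy group as in step 21.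

Step 26
Reactants: 45 dodeca-O-benzyl trimer 4-ol
Product: 46 CNP0159291.1
Conditions: H2, Pd(OH)2/C, THF/MeOH/H2O, rt
Reagents that add atoms: none
Why: Hydrogenolysis cleaves the twelve benzyl ethers, and keeping the medium neutral and stopping at full conversion should preserve the benzylic C4 hydroxyl.

**Compound list**

1 | 3,5-bis(benzyloxy)phenol | Oc1cc(OCc2ccccc2)cc(OCc2ccccc2)c1 | starting material
2 | 2-bromo-3,5-bis(benzyloxy)phenol | Oc1cc(OCc2ccccc2)cc(OCc2ccccc2)c1Br | intermediate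
3 | 3-bromo-4,6-bis(benzyloxy)-2-hydroxybenzaldehyde | O=Cc1c(O)c(Br)c(OCc2ccccc2)cc1OCc1ccccc1 | intermediate
4 | 2-bromo-3,5-bis(benzyloxy)-6-(hydroxymethyl)phenol | OCc1c(O)c(Br)c(OCc2ccccc2)cc1OCc1ccccc1 | intermediate
5 | bis(trimethylsilyl) ether of 4 | C[Si](C)(C)OCc1c(O[Si](C)(C)C)c(Br)c(OCc2ccccc2)cc1OCc1ccccc1 | intermediate
6 | lithium 3,5-bis(benzyloxy)-2-(trimethylsilyl)-6-[(trimethylsilyloxy)methyl]phenolate | [Li+].[O-]c1c(CO[Si](C)(C)C)c(OCc2ccccc2)cc(OCc2ccccc2)c1[Si](C)(C)C | intermediate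
7 | 3,5-bis(benzyloxy)-2-(trimethylsilyl)-6-[(trimethylsilyloxy)methyl]phenyl trifluoromethanesulfonate | C[Si](C)(C)OCc1c(OS(=O)(=O)C(F)(F)F)c([Si](C)(C)C)c(OCc2ccccc2)cc1OCc1ccccc1 | intermediate
8 | 3,5-bis(benzyloxy)-2-(hydroxymethyl)-6-(trimethylsilyl)phenyl trifluoromethanesulfonate | OCc1c(OS(=O)(=O)C(F)(F)F)c([Si](C)(C)C)c(OCc2ccccc2)cc1OCc1ccccc1 | intermediate
9 | 3,5-bis(benzyloxy)-2-(bromomethyl)-6-(trimethylsilyl)phenyl trifluoromethanesulfonate | BrCc1c(OS(=O)(=O)C(F)(F)F)c([Si](C)(C)C)c(OCc2ccccc2)cc1OCc1ccccc1 | intermediate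
10 | (R)-4-benzyl-2-oxazolidinone | O=C1N[C@H](Cc2ccccc2)CO1 | starting material
11 | benzyloxyacetyl chloride | O=C(Cl)COCc1ccccc1 | starting material
12 | lithium salt of 10 | [Li+].O=C1[N-][C@H](Cc2ccccc2)CO1 | intermediate
13 | (R)-4-benzyl-3-(benzyloxyacetyl)oxazolidin-2-one | O=C(COCc1ccccc1)N1[C@H](Cc2ccccc2)COC1=O | intermediate
14 | sodium Z-enolate of 13 | [Na+].[O-]/C(=C\OCc1ccccc1)N1[C@H](Cc2ccccc2)COC1=O | intermediate
15 | (R)-4-benzyl-3-[(2S)-2-(benzyloxy)-3-[4,6-bis(benzyloxy)-2-(trifluoromethylsulfonyloxy)-3-(trimethylsilyl)phenyl]propanoyl]oxazolidin-2-one | O=C([C@@H](OCc1ccccc1)Cc1c(OCc2ccccc2)cc(OCc2ccccc2)c([Si](C)(C)C)c1OS(=O)(=O)C(F)(F)F)N1[C@H](Cc2ccccc2)COC1=O | intermediate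
16 | (2S)-2-(benzyloxy)-3-[4,6-bis(benzyloxy)-2-(trifluoromethylsulfonyloxy)-3-(trimethylsilyl)phenyl]propan-1-ol | OC[C@@H](OCc1ccccc1)Cc1c(OCc2ccccc2)cc(OCc2ccccc2)c([Si](C)(C)C)c1OS(=O)(=O)C(F)(F)F | intermediate
17 | (2S)-2-(benzyloxy)-3-[4,6-bis(benzyloxy)-2-(trifluoromethylsulfonyloxy)-3-(trimethylsilyl)phenyl]propanal | O=C[C@@H](OCc1ccccc1)Cc1c(OCc2ccccc2)cc(OCc2ccccc2)c([Si](C)(C)C)c1OS(=O)(=O)C(F)(F)F | intermediate
18 | 1-(benzyloxy)-4-bromobenzene | Brc1ccc(OCc2ccccc2)cc1 | starting material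
19 | 4-(benzyloxy)phenylmagnesium bromide | Br[Mg]c1ccc(OCc2ccccc2)cc1 | intermediate
20 | (1S,2S)-2-(benzyloxy)-1-[4-(benzyloxy)phenyl]-3-[4,6-bis(benzyloxy)-2-(trifluoromethylsulfonyloxy)-3-(trimethylsilyl)phenyl]propan-1-ol (syn alcohol, key-step precursor) | O[C@@H](c1ccc(OCc2ccccc2)cc1)[C@@H](OCc1ccccc1)Cc1c(OCc2ccccc2)cc(OCc2ccccc2)c([Si](C)(C)C)c1OS(=O)(=O)C(F)(F)F | intermediate
21 | N,N-dimethylformamide | CN(C)C=O | starting material
22 | potassium alkoxide of 20 | [K+].[O-][C@@H](c1ccc(OCc2ccccc2)cc1)[C@@H](OCc1ccccc1)Cc1c(OCc2ccccc2)cc(OCc2ccccc2)c([Si](C)(C)C)c1OS(=O)(=O)C(F)(F)F | intermediate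
23 | potassium alkoxide carrying the C8–C8a aryne | [K+].[O-][C@@H](c1ccc(OCc2ccccc2)cc1)[C@@H](OCc1ccccc1)CC1=C(OCc2ccccc2)C=C(OCc2ccccc2)C#C1 | intermediate
24 | potassium (2S,3S)-3,5,7-tris(benzyloxy)-2-[4-(benzyloxy)phenyl]chroman-8-ide | [K+].[c-]1c(OCc2ccccc2)cc(OCc2ccccc2)c2c1O[C@@H](c1ccc(OCc3ccccc3)cc1)[C@@H](OCc1ccccc1)C2 | intermediate
25 | potassium hemiaminal alkoxide (DMF adduct of 24; carbinol carbon not defined) | [K+].[O-]C(N(C)C)c1c(OCc2ccccc2)cc(OCc2ccccc2)c2c1O[C@@H](c1ccc(OCc3ccccc3)cc1)[C@@H](OCc1ccccc1)C2 | intermediate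
26 | (2S,3S)-3,5,7-tris(benzyloxy)-2-[4-(benzyloxy)phenyl]chromane-8-carbaldehyde (3,5,7,4'-tetra-O-benzyl-ent-epiafzelechin-8-carbaldehyde, 2,3-cis) | O=Cc1c(OCc2ccccc2)cc(OCc2ccccc2)c2c1O[C@@H](c1ccc(OCc3ccccc3)cc1)[C@@H](OCc1ccccc1)C2 | intermediate
27 | (2S,3S)-3,5,7-tris(benzyloxy)-2-[4-(benzyloxy)phenyl]-8-ethynylchromane | C#Cc1c(OCc2ccccc2)cc(OCc2ccccc2)c2c1O[C@@H](c1ccc(OCc3ccccc3)cc1)[C@@H](OCc1ccccc1)C2 | intermediate
28 | 4-(benzyloxy)benzaldehyde | O=Cc1ccc(OCc2ccccc2)cc1 | starting material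
29 | ethylzinc acetylide of 27 | CC[Zn]C#Cc1c(OCc2ccccc2)cc(OCc2ccccc2)c2c1O[C@@H](c1ccc(OCc3ccccc3)cc1)[C@@H](OCc1ccccc1)C2 | intermediate
30 | (1S)-1-[4-(benzyloxy)phenyl]-3-[(2S,3S)-3,5,7-tris(benzyloxy)-2-(4-benzyloxyphenyl)chroman-8-yl]prop-2-yn-1-ol | O[C@@H](c1ccc(OCc2ccccc2)cc1)C#Cc1c(OCc2ccccc2)cc(OCc2ccccc2)c2c1O[C@@H](c1ccc(OCc3ccccc3)cc1)[C@@H](OCc1ccccc1)C2 | intermediate
31 | 2-bromo-3,5-bis(benzyloxy)phenyl (1R)-1-[4-(benzyloxy)phenyl]-3-[(2S,3S)-3,5,7-tris(benzyloxy)-2-(4-benzyloxyphenyl)chroman-8-yl]prop-2-ynyl ether | Brc1c(OCc2ccccc2)cc(OCc2ccccc2)cc1O[C@H](c1ccc(OCc2ccccc2)cc1)C#Cc1c(OCc2ccccc2)cc(OCc2ccccc2)c2c1O[C@@H](c1ccc(OCc3ccccc3)cc1)[C@@H](OCc1ccccc1)C2 | intermediate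
32 | (2S)-8-bromo-5,7-bis(benzyloxy)-2-[4-(benzyloxy)phenyl]-4-[(2S,3S)-3,5,7-tris(benzyloxy)-2-(4-benzyloxyphenyl)chroman-8-yl]-2H-chromene | O(Cc5ccccc5)c1ccc([C@H]2Oc3c(c(OCc5ccccc5)cc(OCc5ccccc5)c3Br)C(c3c(OCc5ccccc5)cc(OCc5ccccc5)c4c3O[C@@H](c3ccc(OCc5ccccc5)cc3)[C@@H](OCc5ccccc5)C4)=C2)cc1 | intermediate
33 | C3 alkylborane from 32 (boron trans to the C2 aryl, C4 aryl cis to the C2 aryl) | O(Cc5ccccc5)c1ccc([C@H]2Oc3c(c(OCc5ccccc5)cc(OCc5ccccc5)c3Br)[C@@H](c3c(OCc5ccccc5)cc(OCc5ccccc5)c4c3O[C@@H](c3ccc(OCc5ccccc5)cc3)[C@@H](OCc5ccccc5)C4)[C@@H]2B)cc1 | intermediate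
34 | (2R,3S)-8-bromo-5,7-bis(benzyloxy)-2-[4-(benzyloxy)phenyl]-4-[(2S,3S)-3,5,7-tris(benzyloxy)-2-(4-benzyloxyphenyl)chroman-8-yl]chroman-3-ol, 2,3-trans-3,4-trans, C4 aryl cis to C2 aryl | O(Cc5ccccc5)c1ccc([C@H]2Oc3c(c(OCc5ccccc5)cc(OCc5ccccc5)c3Br)[C@@H](c3c(OCc5ccccc5)cc(OCc5ccccc5)c4c3O[C@@H](c3ccc(OCc5ccccc5)cc3)[C@@H](OCc5ccccc5)C4)[C@@H]2O)cc1 | intermediate
35 | (2R)-8-bromo-5,7-bis(benzyloxy)-2-[4-(benzyloxy)phenyl]-4-[(2S,3S)-3,5,7-tris(benzyloxy)-2-(4-benzyloxyphenyl)chroman-8-yl]chroman-3-one, 2,4-cis | O(Cc5ccccc5)c1ccc([C@H]2Oc3c(c(OCc5ccccc5)cc(OCc5ccccc5)c3Br)[C@@H](c3c(OCc5ccccc5)cc(OCc5ccccc5)c4c3O[C@@H](c3ccc(OCc5ccccc5)cc3)[C@@H](OCc5ccccc5)C4)C2=O)cc1 | intermediate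
36 | (2R,3R)-8-bromo-5,7-bis(benzyloxy)-2-[4-(benzyloxy)phenyl]-4-[(2S,3S)-3,5,7-tris(benzyloxy)-2-(4-benzyloxyphenyl)chroman-8-yl]chroman-3-ol, 2,3-cis-3,4-cis | O(Cc5ccccc5)c1ccc([C@H]2Oc3c(c(OCc5ccccc5)cc(OCc5ccccc5)c3Br)[C@@H](c3c(OCc5ccccc5)cc(OCc5ccccc5)c4c3O[C@@H](c3ccc(OCc5ccccc5)cc3)[C@@H](OCc5ccccc5)C4)[C@H]2O)cc1 | intermediate
37 | 3-O-benzyl ether of 36 (dimer 8-bromide, middle unit all-cis) | O(Cc5ccccc5)c1ccc([C@H]2Oc3c(c(OCc5ccccc5)cc(OCc5ccccc5)c3Br)[C@@H](c3c(OCc5ccccc5)cc(OCc5ccccc5)c4c3O[C@@H](c3ccc(OCc5ccccc5)cc3)[C@@H](OCc5ccccc5)C4)[C@H]2OCc5ccccc5)cc1 | intermediate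
38 | aryne from 20 with free hydroxyl | O[C@@H](c1ccc(OCc2ccccc2)cc1)[C@@H](OCc1ccccc1)CC1=C(OCc2ccccc2)C=C(OCc2ccccc2)C#C1 | intermediate
39 | (2S,3S)-3,5,7-tris(benzyloxy)-2-[4-(benzyloxy)phenyl]chromane (3,5,7,4'-tetra-O-benzyl-ent-epiafzelechin) | c1c(OCc2ccccc2)cc(OCc2ccccc2)c2c1O[C@@H](c1ccc(OCc3ccccc3)cc1)[C@@H](OCc1ccccc1)C2 | intermediate
40 | (2S,3S,4R)-3,5,7-tris(benzyloxy)-2-[4-(benzyloxy)phenyl]chroman-4-ol, 2,3-cis-3,4-trans | c1c(OCc2ccccc2)cc(OCc2ccccc2)c2c1O[C@@H](c1ccc(OCc3ccccc3)cc1)[C@@H](OCc1ccccc1)[C@@H]2O | intermediate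
41 | (2S,3R)-3,5,7-tris(benzyloxy)-2-[4-(benzyloxy)phenyl]chroman-4-one, 2,3-cis | c1c(OCc2ccccc2)cc(OCc2ccccc2)c2c1O[C@@H](c1ccc(OCc3ccccc3)cc1)[C@@H](OCc1ccccc1)C2=O | intermediate
42 | 8-lithio derivative of 37 | O(Cc5ccccc5)c1ccc([C@H]2Oc3c(c(OCc5ccccc5)cc(OCc5ccccc5)c3[Li])[C@@H](c3c(OCc5ccccc5)cc(OCc5ccccc5)c4c3O[C@@H](c3ccc(OCc5ccccc5)cc3)[C@@H](OCc5ccccc5)C4)[C@H]2OCc5ccccc5)cc1 | intermediate
43 | trimeric tertiary alcohol: top unit (2S,3R, 2,3-cis) with OH and the middle-unit C8 on its C4 (this carbon not defined); middle and bottom units as in 37 | O(Cc5ccccc5)c1ccc([C@H]2Oc3c(c(OCc5ccccc5)cc(OCc5ccccc5)c3C3(O)c4c(OCc5ccccc5)cc(OCc5ccccc5)cc4O[C@@H](c4ccc(OCc5ccccc5)cc4)[C@H]3OCc5ccccc5)[C@@H](c3c(OCc5ccccc5)cc(OCc5ccccc5)c4c3O[C@@H](c3ccc(OCc5ccccc5)cc3)[C@@H](OCc5ccccc5)C4)[C@H]2OCc5ccccc5)cc1 | intermediate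
44 | dodeca-O-benzyl trimer: top unit 2S,3S all-cis, linked C4→C8 to middle unit 2R,3R all-cis, linked C4→C8 to bottom unit 2S,3S with C4 as CH2 | O(Cc5ccccc5)c1ccc([C@H]2Oc3c(c(OCc5ccccc5)cc(OCc5ccccc5)c3[C@H]3c4c(OCc5ccccc5)cc(OCc5ccccc5)cc4O[C@@H](c4ccc(OCc5ccccc5)cc4)[C@H]3OCc5ccccc5)[C@@H](c3c(OCc5ccccc5)cc(OCc5ccccc5)c4c3O[C@@H](c3ccc(OCc5ccccc5)cc3)[C@@H](OCc5ccccc5)C4)[C@H]2OCc5ccccc5)cc1 | intermediate
45 | dodeca-O-benzyl trimer 4-ol: as 44 with 4R hydroxyl on the bottom unit (3,4-trans) | O(Cc5ccccc5)c1ccc([C@H]2Oc3c(c(OCc5ccccc5)cc(OCc5ccccc5)c3[C@H]3c4c(OCc5ccccc5)cc(OCc5ccccc5)cc4O[C@@H](c4ccc(OCc5ccccc5)cc4)[C@H]3OCc5ccccc5)[C@@H](c3c(OCc5ccccc5)cc(OCc5ccccc5)c4c3O[C@@H](c3ccc(OCc5ccccc5)cc3)[C@@H](OCc5ccccc5)[C@@H]4O)[C@H]2OCc5ccccc5)cc1 | intermediate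
46 | CNP0159291.1: top (2S,3S)-2,3-cis-3,4-cis flavan-3-ol unit, middle (2R,3R)-2,3-cis-3,4-cis unit, bottom (2S,3S,4R)-flavan-3,4-diol unit, both links C4→C8 | Oc1ccc([C@H]2Oc3c(c(O)cc(O)c3[C@H]3c4c(O)cc(O)cc4O[C@@H](c4ccc(O)cc4)[C@H]3O)[C@@H](c3c(O)cc(O)c4c3O[C@@H](c3ccc(O)cc3)[C@@H](O)[C@@H]4O)[C@H]2O)cc1 | target

**Step count and risks**

Total step count: 26. Longest linear sequence: 22 steps (steps 1–5, 7–19 and 23–26).

Step 11 is the most likely to fail. The C8 aryl anion may be protonated before it reaches DMF, the triflyl group may be transferred from the aryl triflate to the alkoxide before fluoride acts, or the aryne may be captured intermolecularly by DMF. The fallback uses known chemistry and sets out from 39, which step 20 makes from the same precursor 20 by the protonating variant of the cyclisation. Electrophilic bromination with N-bromosuccinimide, which in 5,7-dibenzyloxyflavans goes to C8, should give (2S,3S)-8-bromo-3,5,7-tris(benzyloxy)-2-[4-(benzyloxy)phenyl]chromane F1. Bromine–lithium exchange with t-BuLi at −78 °C gives the 8-lithio flavan F2, DMF converts it into the lithium hemiaminal alkoxide F3, and aqueous work-up brings the route back at 26.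

Step 14 comes next. The alkoxyphosphonium intermediate may ionise to a propargyl/allenyl cation stabilised by both aryl groups, which would erode the configuration at C2 or divert the phenol to the allenyl terminus. The fallback gives up control at C2, makes the cation an asset and bypasses steps 14 and 15. It sets out from alkyne 27, which is acylated with 4-(benzyloxy)benzoyl chloride (PdCl2(PPh3)2, CuI, Et3N) to the ynone F4. Acid-mediated condensation of F4 with phenol 2 (HBF4, AcOH), the classical flavylium synthesis from phenols and aryl ethynyl ketones, should give the 4-aryl flavylium tetrafluoroborate F5. NaBH4 adds hydride at C2, C4 being shielded by its aryl group, to give 32 together with its C2 epimer F6. Step 16 applied to this mixture gives 34 and the diastereomeric all-trans alcohol F7, which differ as diastereomers because the bottom unit is homochiral and are separated by chromatography. The route is rejoined at 34, at the cost of roughly half the material.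

Step 25 is the third. Hydride abstraction may be unselective between the bottom-unit methylene, the benzylic C2–H positions and the interflavan methines, or the new alcohol may be oxidised further to the ketone. The fallback sets out from 44 and replaces the quinone by lead tetraacetate (Pb(OAc)4, benzene, rt), a known C4 acetoxylation of protected flavan-3-ols that responds to steric access more than to cation stability and stops at the ester oxidation level, to give the 4-acetate F8. Methanolysis (K2CO3, MeOH) with acyl–oxygen cleavage then returns the route at 45 with the 3,4-trans configuration intact.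

**Further compounds**

F1 | step 11 | (2S,3S)-8-bromo-3,5,7-tris(benzyloxy)-2-[4-(benzyloxy)phenyl]chromane | Brc1c(OCc2ccccc2)cc(OCc2ccccc2)c2c1O[C@@H](c1ccc(OCc3ccccc3)cc1)[C@@H](OCc1ccccc1)C2
F2 | step 11 | (2S,3S)-3,5,7-tris(benzyloxy)-2-[4-(benzyloxy)phenyl]chroman-8-yllithium | [Li]c1c(OCc2ccccc2)cc(OCc2ccccc2)c2c1O[C@@H](c1ccc(OCc3ccccc3)cc1)[C@@H](OCc1ccccc1)C2
F3 | step 11 | lithium hemiaminal alkoxide (DMF adduct of F2) | [Li+].[O-]C(N(C)C)c1c(OCc2ccccc2)cc(OCc2ccccc2)c2c1O[C@@H](c1ccc(OCc3ccccc3)cc1)[C@@H](OCc1ccccc1)C2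
F4 | step 14 | 1-[4-(benzyloxy)phenyl]-3-[(2S,3S)-3,5,7-tris(benzyloxy)-2-(4-benzyloxyphenyl)chroman-8-yl]prop-2-yn-1-one | O=C(c1ccc(OCc2ccccc2)cc1)C#Cc1c(OCc2ccccc2)cc(OCc2ccccc2)c2c1O[C@@H](c1ccc(OCc3ccccc3)cc1)[C@@H](OCc1ccccc1)C2
F5 | step 14 | 8-bromo-5,7-bis(benzyloxy)-2-[4-(benzyloxy)phenyl]-4-[(2S,3S)-3,5,7-tris(benzyloxy)-2-(4-benzyloxyphenyl)chroman-8-yl]chromenylium tetrafluoroborate | F[B-](F)(F)F.Brc1c(OCc2ccccc2)cc(OCc2ccccc2)c2c(-c3c(OCc4ccccc4)cc(OCc4ccccc4)c4c3O[C@@H](c3ccc(OCc5ccccc5)cc3)[C@@H](OCc3ccccc3)C4)cc(-c3ccc(OCc4ccccc4)cc3)[o+]c12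
F6 | step 14 | C2 epimer of 32 ((2R)-2H-chromene) | O(Cc5ccccc5)c1ccc([C@@H]2Oc3c(c(OCc5ccccc5)cc(OCc5ccccc5)c3Br)C(c3c(OCc5ccccc5)cc(OCc5ccccc5)c4c3O[C@@H](c3ccc(OCc5ccccc5)cc3)[C@@H](OCc5ccccc5)C4)=C2)cc1
F7 | step 14 | diastereomer of 34 with the (2S,3R) all-trans middle unit | O(Cc5ccccc5)c1ccc([C@@H]2Oc3c(c(OCc5ccccc5)cc(OCc5ccccc5)c3Br)[C@H](c3c(OCc5ccccc5)cc(OCc5ccccc5)c4c3O[C@@H](c3ccc(OCc5ccccc5)cc3)[C@@H](OCc5ccccc5)C4)[C@H]2O)cc1
F8 | step 25 | 4-O-acetate of 45 (bottom unit 4R, 3,4-trans) | O(Cc5ccccc5)c1ccc([C@H]2Oc3c(c(OCc5ccccc5)cc(OCc5ccccc5)c3[C@H]3c4c(OCc5ccccc5)cc(OCc5ccccc5)cc4O[C@@H](c4ccc(OCc5ccccc5)cc4)[C@H]3OCc5ccccc5)[C@@H](c3c(OCc5ccccc5)cc(OCc5ccccc5)c4c3O[C@@H](c3ccc(OCc5ccccc5)cc3)[C@@H](OCc5ccccc5)[C@@H]4OC(C)=O)[C@H]2OCc5ccccc5)cc1
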